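**Retrosynthetic overview**
1. Ring A is numbered C1 (CH3), C2–H, C3–H, C4 (4-hydroxyphenyl), C5 (bearing the methide carbon C7), C6 (bearing the alkyne C8≡C9). Its two most hindered substituents sit on the adjacent carbons C5 and C6, which can serve as the two ends of an aryne triple bond.
2. Target ⇐ triaryl carbinol tris(methyl ether): cleavage of three O–CH3 bonds and ionisation/dehydration at C7 to the quinone methide.
3. Carbinol ⇐ C5≡C6 aryne (from 3-chloro-4'-methoxy-4-methylbiphenyl) + lithium 4-methoxyphenylacetylide (C6–C8) + 4-methoxybenzophenone (C5–C7), in one pot.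
4. Chlorobiaryl ⇐ 4-bromo-2-chlorotoluene + 4-methoxyphenylboronic acid (C4–aryl bond, Suzuki coupling).
5. No ring is formed in the route; all five six-membered rings are bought intact and only joined.

Key step: step 2

Remark on the chemistry: the target SMILES carries no stereodescriptor and the molecule has no stereocentre; its biaryl and aryl–C7 axes are assumed to rotate freely. No enantioselective step is therefore needed. The C7 carbinol centre of the intermediate is made racemic and is destroyed in the last step.

**Route**

Step 1
Reactants: 1 4-bromo-2-chlorotoluene; 2 4-methoxyphenylboronic acid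
Product: 3 3-chloro-4'-methoxy-4-methylbiphenyl
Conditions: Pd(PPh3)4 (cat.), K2CO3, toluene–EtOH–H2O, 80 °C
Reagents that add atoms: none
Why: Suzuki–Miyaura coupling in which Pd(PPh3)4 inserts into the C–Br bond much faster than into the C–Cl bond, so the chloride needed for aryne generation is kept.

Step 2
Reactants: 3 3-chloro-4'-methoxy-4-methylbiphenyl; 4 4-ethynylanisole; 5 4-methoxybenzophenone
Product: 11 (4-methoxyphenyl)[6-(4-methoxyphenyl)-2-[(4-methoxyphenyl)ethynyl]-3-methylphenyl](phenyl)methanol (racemic), via lithium acetylide 6 (not isolated), via 2-lithio chlorobiaryl 7 (not isolated), via aryne 8 (not isolated), via ortho-alkynyl aryllithium 9 (not isolated), via lithium alkoxide 10 (not isolated)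
Conditions: 4 (2 equiv), n-BuLi (2 equiv), THF, −78 °C; add 3, then LiTMP (1.5 equiv, from TMPH and n-BuLi) dropwise, THF–pentane, −78 → 0 °C; recool to −78 °C, 5 (3 equiv); AcOH, −78 °C
Reagents that add atoms: none
Why: Proposed new method: LiTMP removes C5–H, the only ring proton ortho to chlorine and further acidified by the C4 aryl group, and aryllithium 7 expels LiCl to give the single aryne 8 (C5≡C6); acetylide 6 adds at C6, and the new C5 aryllithium 9 is captured by the non-enolisable ketone 5 at −78 °C to give alkoxide 10, which is protonated cold. The closest known reaction type is the base-mediated alkynylation of aryl chlorides through arynes with interception of the ortho-alkynyl arylmetal by a simple electrophile, combined with the known addition of 2,6-disubstituted aryllithiums to diaryl ketones; using a diaryl ketone as the third component in one pot is the untested part. No ring is closed. The C7 carbinol centre forms racemic and needs no control, because it becomes sp2 in step 3. The selectivity required is acetylide attack at C6 rather than C5: the C4 aryl group shields C5 and inductively stabilises the negative charge developing there (the same bias that sends nucleophiles to the distal carbon of 3-arylbenzynes in m-terphenyl syntheses), whereas the C1 methyl opposes this only weakly. Preformed acetylide with no free alkyne, slow addition of the amide, low temperature and a cold acidic quench guard against protonation of 9, its addition to a second aryne, and addition of alkoxide 10 to the alkyne.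

Step 3
Reactants: 11 (4-methoxyphenyl)[6-(4-methoxyphenyl)-2-[(4-methoxyphenyl)ethynyl]-3-methylphenyl](phenyl)methanol
Product: 13 selaginellin A, via triarylmethyl cation 12 (not isolated)
Conditions: BBr3 (excess), CH2Cl2, −78 → 0 °C; then H2O/aq. NaHCO3
Reagents that add atoms: none
Why: BBr3 ionises the tertiary triaryl carbinol to the anisyl-stabilised cation 12, bromide removes the methyl group of its oxocarbenium form to give the quinone methide directly (fuchsone formation), and the two remaining anisole ethers undergo the usual BBr3 ether cleavage and are freed as phenols on aqueous work-up.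

**Compound list**
1 | 4-bromo-2-chlorotoluene | Cc1ccc(Br)cc1Cl | starting material
2 | 4-methoxyphenylboronic acid | COc1ccc(B(O)O)cc1 | starting material
3 | 3-chloro-4'-methoxy-4-methylbiphenyl | Cc1ccc(-c2ccc(OC)cc2)cc1Cl | intermediate
4 | 4-ethynylanisole | C#Cc1ccc(OC)cc1 | starting material
5 | 4-methoxybenzophenone | COc1ccc(C(=O)c2ccccc2)cc1 | starting material
6 | lithium 4-methoxyphenylacetylide | [Li]C#Cc1ccc(OC)cc1 | intermediate
7 | (3-chloro-4'-methoxy-4-methylbiphenyl-2-yl)lithium | Cc1ccc(-c2ccc(OC)cc2)c([Li])c1Cl | intermediate
8 | 3-(4-methoxyphenyl)-6-methylbenzyne (C5≡C6 aryne) | CC1=CC=C(c2ccc(OC)cc2)C#C1 | intermediate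
9 | [6-(4-methoxyphenyl)-2-[(4-methoxyphenyl)ethynyl]-3-methylphenyl]lithium | Cc1ccc(-c2ccc(OC)cc2)c([Li])c1C#Cc1ccc(OC)cc1 | intermediate
10 | lithium (4-methoxyphenyl)[6-(4-methoxyphenyl)-2-[(4-methoxyphenyl)ethynyl]-3-methylphenyl](phenyl)methanolate (racemic) | Cc1ccc(-c2ccc(OC)cc2)c(C(O[Li])(c2ccccc2)c2ccc(OC)cc2)c1C#Cc1ccc(OC)cc1 | intermediate
11 | (4-methoxyphenyl)[6-(4-methoxyphenyl)-2-[(4-methoxyphenyl)ethynyl]-3-methylphenyl](phenyl)methanol (racemic) | Cc1ccc(-c2ccc(OC)cc2)c(C(O)(c2ccccc2)c2ccc(OC)cc2)c1C#Cc1ccc(OC)cc1 | intermediate
12 | (4-methoxyphenyl)[6-(4-methoxyphenyl)-2-[(4-methoxyphenyl)ethynyl]-3-methylphenyl](phenyl)methylium | Cc1ccc(-c2ccc(OC)cc2)c([C+](c2ccccc2)c2ccc(OC)cc2)c1C#Cc1ccc(OC)cc1 | intermediate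
13 | selaginellin A, 4-[[6-(4-hydroxyphenyl)-2-[(4-hydroxyphenyl)ethynyl]-3-methylphenyl](phenyl)methylidene]cyclohexa-2,5-dien-1-one | Cc1ccc(-c2ccc(O)cc2)c(C(=C2C=CC(=O)C=C2)c2ccccc2)c1C#Cc1ccc(O)cc1 | target

**Totals**
Total step count: 3. Longest linear sequence: 3 steps (1 → 3 → 11 → 13).

**Steps most likely to fail**

Step 2 (proposed new method). What may go wrong:
- acetylide addition at the wrong aryne carbon (C5 instead of C6);
- proton transfer from tetramethylpiperidine to the C5 aryllithium before the ketone arrives;
- competing benzylic deprotonation of the C1 methyl;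
- addition of the C5 aryllithium to a second aryne;
- sluggish addition of the 2,6-disubstituted aryllithium to the diaryl ketone;
- cyclisation of the alkoxide onto the alkyne on warming.

Fallback (known reactions only, from 1, returning at 11): the two crowded bonds would be made separately. LDA in THF at −78 °C removes the proton of 1 flanked by bromine and chlorine (ortho-metalation between two halogens), and the aryllithium is added to ketone 5 to give (6-bromo-2-chloro-3-methylphenyl)(4-methoxyphenyl)(phenyl)methanol F1. Suzuki coupling of the bromide of F1 with 2 (Pd(dppf)Cl2, K2CO3, dioxane–H2O, 90 °C) gives [2-chloro-6-(4-methoxyphenyl)-3-methylphenyl](4-methoxyphenyl)(phenyl)methanol F2. Copper-free Sonogashira coupling of the aryl chloride of F2 with 4 (PdCl2(MeCN)2/XPhos, Cs2CO3, MeCN, 80 °C) then gives 11. The position of each substituent is fixed by the halogen pattern of 1, so aryne regiochemistry no longer matters.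

Step 3. What may go wrong:
- Friedel–Crafts closure of the C7 cation onto the C4 aryl ring (9,9-diarylfluorene formation);
- bromoboration or HBr addition across the C8≡C9 alkyne;
- incomplete cleavage of the two ordinary anisole ethers.

Fallback (from 11, returning at 13): the ethers would be cleaved without acid. Sodium ethanethiolate in DMF at 120–130 °C (SN2 demethylation), followed by neutral work-up, gives 4-[hydroxy[6-(4-hydroxyphenyl)-2-[(4-hydroxyphenyl)ethynyl]-3-methylphenyl](phenyl)methyl]phenol F3. Brief exposure of F3 to dilute acetic acid then dehydrates the 4-hydroxyphenyl carbinol to the quinone methide 13.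

Step 1. What may go wrong:
- competing oxidative addition at the C–Cl bond (over-arylation);
- protodeboronation or homocoupling of the boronic acid.

Fallback (from 1, returning at 3): the polarity of the coupling would be reversed. Bromine–magnesium exchange of 1 with i-PrMgCl·LiCl (THF, −15 °C; the chloride does not exchange) gives (3-chloro-4-methylphenyl)magnesium chloride F4. ZnCl2 converts F4 into (3-chloro-4-methylphenyl)zinc chloride F5. Negishi coupling of F5 with commercial 4-iodoanisole (COc1ccc(I)cc1; Pd(PPh3)4, THF, 25–50 °C) gives 3.

**Further compounds**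
F1 | step 2 | (6-bromo-2-chloro-3-methylphenyl)(4-methoxyphenyl)(phenyl)methanol (racemic) | Cc1ccc(Br)c(C(O)(c2ccccc2)c2ccc(OC)cc2)c1Cl
F2 | step 2 | [2-chloro-6-(4-methoxyphenyl)-3-methylphenyl](4-methoxyphenyl)(phenyl)methanol (racemic) | Cc1ccc(-c2ccc(OC)cc2)c(C(O)(c2ccccc2)c2ccc(OC)cc2)c1Cl
F3 | step 3 | 4-[hydroxy[6-(4-hydroxyphenyl)-2-[(4-hydroxyphenyl)ethynyl]-3-methylphenyl](phenyl)methyl]phenol (racemic) | Cc1ccc(-c2ccc(O)cc2)c(C(O)(c2ccccc2)c2ccc(O)cc2)c1C#Cc1ccc(O)cc1
F4 | step 1 | (3-chloro-4-methylphenyl)magnesium chloride | Cc1ccc([Mg]Cl)cc1Cl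
F5 | step 1 | (3-chloro-4-methylphenyl)zinc chloride | Cc1ccc([Zn]Cl)cc1Cl
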